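In ring A the bromines at C2 and C5 stand in a 1,4-relationship and bracket the adjacent oxygenated carbons C3 (ether to ring B) and C4 (phenol). C1 holds CH2OH, C6 only hydrogen. That pattern is what a para-benzyne leaves after picking up two atoms, so the plan cuts the C3-C4 bond and both ring A C-Br bonds together. One operation, a Bergman cycloaromatisation in the presence of excess CBr4, builds ring A onto the crowded ether oxygen already in place. It also sets the C2 bromine, which is out of reach of electrophilic bromination. The precursor 17 is an acyclic methyl 2,3-dialkynylacrylate with cis alkynes, one ending in the ring B aryloxy group, the other in methoxy.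

Key step: step 9

Remarks on the chemistry
- Numbering: C1-C6 are the ring A atoms of the target and also the six carbons of the hex-3-ene-1,5-diyne unit that becomes ring A. C1 is the ester-bearing alkene carbon, C6 the alkene CH, C2≡C3 the aryloxy alkyne and C5≡C4 the methoxy alkyne. In ring B, C1' bears the carbon substituent, C2' the ether oxygen, C3' and C4' oxygen, C5' bromine and C6' hydrogen.
- Geometry: the two bromines in 8, bromine and alkynyl in 14, and the two alkynyl groups in 17 are cis. By the sequence rules 8 and 14 are Z, but 17 is E, because CO2Me outranks alkynyl at C1.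
- Ethynyl ether: the usual passage from a phenol to its ethynyl ether (1,2-dichlorovinyl ether from trichloroethylene, then n-BuLi) is not used. n-BuLi would exchange the C5' bromine and add to the ester. Vinylation, bromination and silylamide elimination reach the same acetylide.
- Assumption: methyl 2,3,4-trimethoxybenzoate 1 is bought (it is one Fischer esterification away from 2,3,4-trimethoxybenzoic acid).

Step 1
Reactants: 1 methyl 2,3,4-trimethoxybenzoate
Product: 2 methyl 2-hydroxy-3,4-dimethoxybenzoate
Conditions: BCl3 (1.1 equiv), CH2Cl2, -10 °C to rt; then H2O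
Reagents that add atoms: none
Why: Chelation-directed Lewis acid ether cleavage: BCl3 is held between the ester carbonyl and the ortho methoxy oxygen, so one equivalent removes only the 2'-O-methyl group and spares the 3'- and 4'-methoxy groups and the ester.

Step 2
Reactants: 2 methyl 2-hydroxy-3,4-dimethoxybenzoate
Product: 3 methyl 5-bromo-2-hydroxy-3,4-dimethoxybenzoate
Conditions: NBS (1.05 equiv), MeCN, 0 °C to rt
Reagents that add atoms: N-bromosuccinimide, O=C1CCC(=O)N1Br
Why: Electrophilic aromatic bromination, directed to C5' because that carbon is para to the free phenol and ortho to the 4'-methoxy group, whereas the only other open carbon, C6', lies next to the ester and is served only by the twisted 3'-methoxy group.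

Step 3
Reactants: 3 methyl 5-bromo-2-hydroxy-3,4-dimethoxybenzoate
Product: 4 methyl 5-bromo-2-(ethenyloxy)-3,4-dimethoxybenzoate
Conditions: 2,4,6-trivinylcyclotriboroxane-pyridine complex, Cu(OAc)2 (2.2 equiv), pyridine, CH2Cl2, rt
Reagents that add atoms: 2,4,6-trivinylcyclotriboroxane-pyridine complex, C=CB1OB(C=C)OB(C=C)O1.c1ccncc1
Why: Chan-Lam-type oxidative C-O coupling, in which the vinyl group passes from boron to divalent copper and is joined to the phenoxide at room temperature under weakly basic conditions that leave the aryl bromide and the ester alone.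

Step 4
Reactants: 4 methyl 5-bromo-2-(ethenyloxy)-3,4-dimethoxybenzoate
Product: 6 methyl 5-bromo-2-{[(Z)-2-bromoethenyl]oxy}-3,4-dimethoxybenzoate, via 1,2-dibromoethyl ether 5 (not isolated)
Conditions: Br2 (1.0 equiv), CH2Cl2, -78 °C; DBU (1.5 equiv), -78 °C to rt
Reagents that add atoms: bromine, BrBr
Why: Addition-elimination on an enol ether: bromine adds to the electron-rich vinyl group far faster than it attacks the deactivated ring, and the amidine base then removes HBr from the labile alpha-bromo ether 5, a sequence that gives mainly the Z 2-bromovinyl ether with simple vinyl ethers.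

Step 5
Reactants: 7 methyl propiolate
Product: 8 methyl (Z)-2,3-dibromoprop-2-enoate
Conditions: Br2, CCl4, 70 °C; fractional distillation
Reagents that add atoms: bromine, BrBr
Why: Thermal bromine addition to an alkynoate under equilibrating bromine-atom conditions, the established entry to this enediyne building block, gives mainly the isomer with cis bromines (ionic addition in the cold would give the useless trans dibromide), and the minor E isomer is removed by distillation.

Step 6
Reactants: 9 chloroacetaldehyde dimethyl acetal
Product: 11 methoxyacetylene (methoxyethyne), via sodium methoxyacetylide 10 (not isolated)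
Conditions: NaNH2 (3.1 equiv), NH3 (l), -33 °C; cold aq. NaCl; distilled into THF at -78 °C (shield)
Reagents that add atoms: none
Why: Classical base-induced double elimination of a haloacetal (loss of methanol, then of HCl) gives the alkynyl ether as its sodium salt 10, which the quench protonates, and the volatile product is distilled directly into cold THF and used as a solution.

Step 7
Reactants: 11 methoxyacetylene; 8 methyl (Z)-2,3-dibromoprop-2-enoate
Product: 14 methyl (Z)-2-bromo-5-methoxypent-2-en-4-ynoate, via lithium methoxyacetylide 12 (not isolated), via methoxyethynylzinc chloride 13 (not isolated)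
Conditions: 11, n-BuLi, THF, -78 °C; ZnCl2, -78 to 0 °C; 8, Pd(PPh3)4 (3 mol %), 0 °C to rt
Reagents that add atoms: none
Why: Site-selective Negishi alkynylation: zerovalent palladium inserts first into the less hindered and more electrophilic beta C-Br bond of the 2,3-dibromoacrylate with retention of geometry, and an alkoxyethynylzinc halide couples without the ammonium salts that can hydrate an ynol ether.

Step 8
Reactants: 6 methyl 5-bromo-2-{[(Z)-2-bromoethenyl]oxy}-3,4-dimethoxybenzoate; 14 methyl (Z)-2-bromo-5-methoxypent-2-en-4-ynoate
Product: 17 methyl (2E)-2-{[4-bromo-2,3-dimethoxy-6-(methoxycarbonyl)phenoxy]ethynyl}-5-methoxypent-2-en-4-ynoate (alkynes cis), via potassium aryloxyacetylide 15 (not isolated), via aryloxyethynylzinc chloride 16 (not isolated)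
Conditions: 6, KN(SiMe3)2 (2.1 equiv), THF, -78 °C; ZnCl2, -78 to 0 °C; 14, Pd(PPh3)4 (5 mol %), rt
Reagents that add atoms: none
Why: Anti dehydrobromination of a Z 2-bromovinyl ether, the classical route to aryloxyacetylenes, is run here with a non-nucleophilic silylamide that spares the aryl bromide and the esters, and the derived zinc acetylide undergoes Negishi coupling with retention at the remaining alpha C-Br bond, into which Pd(PPh3)4 inserts at room temperature in preference to the electron-rich aryl bromide.

Step 9
Reactants: 17 methyl (2E)-2-{[4-bromo-2,3-dimethoxy-6-(methoxycarbonyl)phenoxy]ethynyl}-5-methoxypent-2-en-4-ynoate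
Product: 19 methyl 2,5-dibromo-3-[4-bromo-2,3-dimethoxy-6-(methoxycarbonyl)phenoxy]-4-methoxybenzoate, via ring A 2,5-didehydroarene diradical 18 (not isolated)
Conditions: CBr4 (about 200 equiv, 1-2 M), K2CO3 (solid), degassed PhCl, 130 °C, dark, Ar; 17 added over hours by syringe pump
Reagents that add atoms: carbon tetrabromide, BrC(Br)(Br)Br
Why: Proposed new method: on heating, the cis-disposed alkynes of 17 close by Bergman cycloaromatisation, C3 bonding to C4, to give ring A as the sigma,sigma-diradical 18 with its unpaired electrons at C2 and C5, and each radical centre then takes a bromine atom from CBr4 while the two CBr3 radicals combine to C2Br6. The closest known reaction type is the thermal cyclisation of simple (Z)-hex-3-ene-1,5-diynes in CCl4 to 1,4-dichlorobenzenes, which has been shown neither for an enediyne with two ynol ether termini nor for CBr4 as the halogen donor. Ring A closes through the two alkyne termini (six-membered closure, both triple bonds endo to the new ring), and the alternative five-membered fulvene-type closure should stay out of play because it needs bulky, radical-stabilising aryl groups directly on the alkyne carbons. No stereocentre arises, and the one geometric requirement, cis alkynes, is built into 8 and carried through two couplings that retain alkene geometry. Electronegative substituents on the bond-forming carbons relieve the in-plane repulsion between the filled alkyne orbitals that accounts for much of the barrier, so the two oxygens should ease closure, and neither O-methyl nor O-aryl has the beta C-H bond through which higher alkyl ynol ethers fragment to ketenes on heating. The selectivity needed is bromine capture ahead of ring reopening, hydrogen abstraction, attack on ring B and Kharasch-type chain addition of CBr3 radicals to unreacted ynol ether, and it is secured by a substrate that has only strong methyl, aryl and vinyl C-H bonds and a ring B blocked at both ortho positions, by CBr4 at molar concentration, and by slow addition, which keeps the stationary concentration of 17 very low.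

Step 10
Reactants: 19 methyl 2,5-dibromo-3-[4-bromo-2,3-dimethoxy-6-(methoxycarbonyl)phenoxy]-4-methoxybenzoate
Product: 20 methyl 2,5-dibromo-3-[4-bromo-2,3-dihydroxy-6-(methoxycarbonyl)phenoxy]-4-hydroxybenzoate
Conditions: BBr3 (8 equiv), CH2Cl2, -78 to 0 °C; ice-water
Reagents that add atoms: none
Why: Lewis acid cleavage of the three aryl methyl ethers with BBr3, which leaves methyl benzoates and the diaryl ether intact at or below 0 °C, is placed before the reduction so that no benzylic alcohol is exposed to a reagent that would turn it into a benzylic bromide.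

Step 11
Reactants: 20 methyl 2,5-dibromo-3-[4-bromo-2,3-dihydroxy-6-(methoxycarbonyl)phenoxy]-4-hydroxybenzoate
Product: 21 CNP0104332.0, 2,5-dibromo-3-[4-bromo-2,3-dihydroxy-6-(hydroxymethyl)phenoxy]-4-hydroxybenzyl alcohol
Conditions: i-Bu2AlH (12 equiv), THF, -78 to 0 °C; aq. potassium sodium tartrate
Reagents that add atoms: none
Why: Hydride reduction of both esters by excess i-Bu2AlH after the three phenols have been taken up as aluminium phenoxides, with the aryl bromides inert and a cold, near-neutral tartrate work-up free of alcohols protecting the two para-hydroxybenzyl alcohol units from quinone methide formation.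

Compound list
1 | methyl 2,3,4-trimethoxybenzoate | COC(=O)c1ccc(OC)c(OC)c1OC | starting material
2 | methyl 2-hydroxy-3,4-dimethoxybenzoate | COC(=O)c1ccc(OC)c(OC)c1O | intermediate
3 | methyl 5-bromo-2-hydroxy-3,4-dimethoxybenzoate | COC(=O)c1cc(Br)c(OC)c(OC)c1O | intermediate
4 | methyl 5-bromo-2-(ethenyloxy)-3,4-dimethoxybenzoate | C=COc1c(C(=O)OC)cc(Br)c(OC)c1OC | intermediate
5 | methyl 5-bromo-2-(1,2-dibromoethoxy)-3,4-dimethoxybenzoate (racemic, not isolated) | BrCC(Br)Oc1c(C(=O)OC)cc(Br)c(OC)c1OC | intermediate
6 | methyl 5-bromo-2-{[(Z)-2-bromoethenyl]oxy}-3,4-dimethoxybenzoate | Br/C=C\Oc1c(C(=O)OC)cc(Br)c(OC)c1OC | intermediate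
7 | methyl propiolate | C#CC(=O)OC | starting material
8 | methyl (Z)-2,3-dibromoprop-2-enoate | COC(=O)/C(Br)=C/Br | intermediate
9 | chloroacetaldehyde dimethyl acetal | COC(CCl)OC | starting material
10 | sodium methoxyacetylide (not isolated) | [Na]C#COC | intermediate
11 | methoxyacetylene | C#COC | intermediate
12 | lithium methoxyacetylide (not isolated) | [Li]C#COC | intermediate
13 | (methoxyethynyl)zinc chloride (not isolated) | Cl[Zn]C#COC | intermediate
14 | methyl (Z)-2-bromo-5-methoxypent-2-en-4-ynoate | COC(=O)/C(Br)=C/C#COC | intermediate
15 | potassium [4-bromo-2,3-dimethoxy-6-(methoxycarbonyl)phenoxy]acetylide (not isolated) | [K]C#COc1c(C(=O)OC)cc(Br)c(OC)c1OC | intermediate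
16 | {[4-bromo-2,3-dimethoxy-6-(methoxycarbonyl)phenoxy]ethynyl}zinc chloride (not isolated) | Cl[Zn]C#COc1c(C(=O)OC)cc(Br)c(OC)c1OC | intermediate
17 | methyl (2E)-2-{[4-bromo-2,3-dimethoxy-6-(methoxycarbonyl)phenoxy]ethynyl}-5-methoxypent-2-en-4-ynoate (alkynes cis) | COC(=O)/C(C#COc1c(C(=O)OC)cc(Br)c(OC)c1OC)=C/C#COC | intermediate
18 | methyl 3-[4-bromo-2,3-dimethoxy-6-(methoxycarbonyl)phenoxy]-4-methoxy-2,5-didehydrobenzoate (para-benzyne diradical, unpaired electrons at C2 and C5, not isolated) | COC(=O)c1c[c]c(OC)c(Oc2c(C(=O)OC)cc(Br)c(OC)c2OC)[c]1 | intermediate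
19 | methyl 2,5-dibromo-3-[4-bromo-2,3-dimethoxy-6-(methoxycarbonyl)phenoxy]-4-methoxybenzoate | COC(=O)c1cc(Br)c(OC)c(Oc2c(C(=O)OC)cc(Br)c(OC)c2OC)c1Br | intermediate
20 | methyl 2,5-dibromo-3-[4-bromo-2,3-dihydroxy-6-(methoxycarbonyl)phenoxy]-4-hydroxybenzoate | COC(=O)c1cc(Br)c(O)c(Oc2c(C(=O)OC)cc(Br)c(O)c2O)c1Br | intermediate
21 | CNP0104332.0, 2,5-dibromo-3-[4-bromo-2,3-dihydroxy-6-(hydroxymethyl)phenoxy]-4-hydroxybenzyl alcohol | OCc1cc(Br)c(O)c(Oc2c(CO)cc(Br)c(O)c2O)c1Br | target

Total number of steps: 11
Longest linear sequence: 8 steps (1, 2, 3, 4, 8, 9, 10, 11)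

Steps most likely to fail

**Step 9 (bears the label).**
- The closure may demand a temperature at which the ynol ethers oligomerise or react with CBr4 in a polar way.
- Tribromomethyl radicals may consume unreacted 17 by chain addition faster than it cyclises.
- The diradical may reopen or abstract hydrogen before the second bromine arrives.

The fallback uses known chemistry only, with ring A bought as an arene instead of being built. It sets out from phenol 3 and comes back to the route at 20. Nucleophilic aromatic substitution of 3 on purchased 1-bromo-2-fluoro-3-nitrobenzene (K2CO3, DMF, 60 °C) comes first; in that arene the bromine is the future C2 bromine and the nitro group activates the fluoride. It should give methyl 5-bromo-2-(2-bromo-6-nitrophenoxy)-3,4-dimethoxybenzoate F1. Reduction with Fe and NH4Cl in aqueous ethanol gives methyl 2-(2-amino-6-bromophenoxy)-5-bromo-3,4-dimethoxybenzoate F2. The amino group sits on the future C4. It steers N-iodosuccinimide to its para position (future C1) to give methyl 2-(2-amino-6-bromo-5-iodophenoxy)-5-bromo-3,4-dimethoxybenzoate F3. It then steers NBS to its one free ortho position (future C5) to give methyl 2-(2-amino-3,6-dibromo-5-iodophenoxy)-5-bromo-3,4-dimethoxybenzoate F4. Diazotisation (NaNO2, aqueous H2SO4, AcOH, 0 °C) gives 2-[4-bromo-2,3-dimethoxy-6-(methoxycarbonyl)phenoxy]-3,6-dibromo-4-iodobenzenediazonium hydrogen sulfate F5. Sandmeyer-type hydroxylation (Cu2O, Cu(NO3)2, water) gives methyl 5-bromo-2-(3,6-dibromo-2-hydroxy-5-iodophenoxy)-3,4-dimethoxybenzoate F6. Palladium-catalysed methoxycarbonylation (Pd(OAc)2, dppp, CO, MeOH, Et3N, 50 °C) takes the C-I bond ahead of the three C-Br bonds. It gives methyl 2,5-dibromo-3-[4-bromo-2,3-dimethoxy-6-(methoxycarbonyl)phenoxy]-4-hydroxybenzoate F7, that is 19 with the C4 oxygen already free. The BBr3 conditions of step 10 turn F7 into 20.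

**Step 8.**
- During the base step, expulsion of the aryloxide can compete with loss of bromide.
- The acetylide can attack the methyl esters while it waits for zinc and for a slow oxidative addition at the crowded alpha C-Br bond.
- Longer times or heat invite insertion into the aryl bromide.

In the fallback the base step and the coupling are separated, and the coupling is moved to a neutral manifold. It sets out from 6 and comes back at 17. Acetylide 15, made as before, is trapped at -78 °C within minutes with Bu3SnCl to give methyl 5-bromo-3,4-dimethoxy-2-{[(tributylstannyl)ethynyl]oxy}benzoate F8, which can be purified on neutral alumina. Stille coupling of F8 with 14 (Pd2(dba)3, AsPh3, THF, rt to 40 °C) then forms the same C1-C2 bond without base or free acetylide.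

**Step 3.** The phenoxide is flanked on both sides and tied to the ester by a hydrogen bond, so transfer of the vinyl group from copper may be too slow. The boroxine would then be used up by protodeboronation and homocoupling.

In the fallback the C-O bond is made by SN2 alkylation instead of by copper. It sets out from 3 and comes back at 4. Alkylation with excess 1,2-dibromoethane (K2CO3, DMF, 60 °C) gives methyl 5-bromo-2-(2-bromoethoxy)-3,4-dimethoxybenzoate F9. E2 elimination (KOt-Bu, THF, 0 °C, short contact) gives 4.

Further compounds
F1 | step 9 | methyl 5-bromo-2-(2-bromo-6-nitrophenoxy)-3,4-dimethoxybenzoate | COC(=O)c1cc(Br)c(OC)c(OC)c1Oc1c(Br)cccc1[N+](=O)[O-]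
F2 | step 9 | methyl 2-(2-amino-6-bromophenoxy)-5-bromo-3,4-dimethoxybenzoate | COC(=O)c1cc(Br)c(OC)c(OC)c1Oc1c(Br)cccc1N
F3 | step 9 | methyl 2-(2-amino-6-bromo-5-iodophenoxy)-5-bromo-3,4-dimethoxybenzoate | Ic1ccc(N)c(Oc2c(C(=O)OC)cc(Br)c(OC)c2OC)c1Br
F4 | step 9 | methyl 2-(2-amino-3,6-dibromo-5-iodophenoxy)-5-bromo-3,4-dimethoxybenzoate | Ic1cc(Br)c(N)c(Oc2c(C(=O)OC)cc(Br)c(OC)c2OC)c1Br
F5 | step 9 | 2-[4-bromo-2,3-dimethoxy-6-(methoxycarbonyl)phenoxy]-3,6-dibromo-4-iodobenzenediazonium hydrogen sulfate | Ic1cc(Br)c([N+]#N)c(Oc2c(C(=O)OC)cc(Br)c(OC)c2OC)c1Br.OS(=O)(=O)[O-]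
F6 | step 9 | methyl 5-bromo-2-(3,6-dibromo-2-hydroxy-5-iodophenoxy)-3,4-dimethoxybenzoate | Ic1cc(Br)c(O)c(Oc2c(C(=O)OC)cc(Br)c(OC)c2OC)c1Br
F7 | step 9 | methyl 2,5-dibromo-3-[4-bromo-2,3-dimethoxy-6-(methoxycarbonyl)phenoxy]-4-hydroxybenzoate | COC(=O)c1cc(Br)c(OC)c(OC)c1Oc1c(Br)c(C(=O)OC)cc(Br)c1O
F8 | step 8 | methyl 5-bromo-3,4-dimethoxy-2-{[(tributylstannyl)ethynyl]oxy}benzoate | CCCC[Sn](CCCC)(CCCC)C#COc1c(C(=O)OC)cc(Br)c(OC)c1OC
F9 | step 3 | methyl 5-bromo-2-(2-bromoethoxy)-3,4-dimethoxybenzoate | BrCCOc1c(C(=O)OC)cc(Br)c(OC)c1OC
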